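A small charge of free catalyst, 5 mol%, stands in teal and grey alike, and the dawn run at 35 °C shows what such a charge does. Your hunch that grey ends above teal needs one number to become a quick estimate.

| flask | substrate | coupling partner | free catalyst | temperature | remark | time |
|---|---|---|---|---|---|---|
| summer | 0.10 M | 0.42 equiv | 5 mol% | 20 °C | run made earlier |  |
| dawn | 0.10 M | 0.40 equiv | 5 mol% | 35 °C | run made earlier |  |
| winter | 0.10 M | 0.51 equiv | 5 mol% | 20 °C | run made earlier |  |
| teal | 0.10 M | 0.340 equiv | 5 mol% | 35 °C |  | 0.40 h |
| grey | 0.10 M | 0.500 equiv | 5 mol% | 35 °C |  | 1.5 h |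

- summer (time / min: product / %, substrate / %): 8.00: 0, 98.4; 15.0: 0, 96.6; 40.0: 1.4, 94.7; 120: 7.2, 90.0
- dawn (time / min: product / %, substrate / %): 4.00: 0.8, 96.9; 8.00: 1.3, 96.3; 20.0: 4.5, 93.5; 50.0: 12.3, 85.8
- winter (time / min: product / %, substrate / %): 8.00: 0.1, 97.6; 15.0: 0, 97.2; 40.0: 1.9, 94.0; 120: 7.6, 87.8

(standard deviation of a reading: 0.5 percentage points)

- steps thought possible: substrate + free catalyst <-> catalyst intermediate A; catalyst intermediate C -> free catalyst + product; coupling partner + catalyst intermediate A -> catalyst intermediate B; free catalyst + product -> spent catalyst; catalyst intermediate B <-> released group + catalyst intermediate C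

- which one finishes higher in amount of product, in percent of the substrate charged ("neither" within 2 percentage points) (teal / grey / neither)
- amount of product at the end, in percent of the substrate charged, teal
- amount of product at the end, in percent of the substrate charged, grey

In the dawn run, product climbs from 1.3% at 8.00 min to 12.3% at 50.0 min, and the reading between, 4.5% at 20.0 min, lies close to that line. The slope is 0.157 h⁻¹, and this is the steady product rate: the fraction of the substrate charged that becomes product per hour while the forms of the catalyst keep a fixed division, a steady state of its round. Can it be carried across different partner charges? At 20 °C, summer and winter differ in partner, 0.42 equiv against 0.51 equiv, yet their last product readings differ by 0.4 percentage points, less than the scatter of 0.5 points. But that pair spans neither the partner charges nor the temperature of these flasks, so carrying the rate over to both is an assumption of this reckoning. Continued from the dawn reading at 8.00 min, the line gives 5.49% for teal at 0.40 h and 22.8% for grey at 1.5 h.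

The forecast names grey as the higher, with 5.3% for teal and 21% for grey, both below this line; of grey it says “falling substrate and possible product-driven catalyst loss should lower it”.

The flasks give 5.00% in teal and 22.6% in grey, so grey ends higher.

    substrate + free catalyst ⇌ catalyst intermediate A (K = 7.00 M⁻¹, k = 0.0920 M⁻¹ s⁻¹, Ea = 68.0 kJ mol⁻¹, ΔH = −20.0 kJ mol⁻¹)
    catalyst intermediate C → free catalyst + product (k = 0.00840 s⁻¹, Ea = 86.0 kJ mol⁻¹)
    coupling partner + catalyst intermediate A → catalyst intermediate B (k = 0.140 M⁻¹ s⁻¹, Ea = 59.0 kJ mol⁻¹)
    free catalyst + product → spent catalyst (k = 0.00190 M⁻¹ s⁻¹, Ea = 56.0 kJ mol⁻¹)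
    catalyst intermediate B ⇌ released group + catalyst intermediate C (K = 0.0410 M, k = 0.00330 s⁻¹, Ea = 88.0 kJ mol⁻¹, ΔH = 9.00 kJ mol⁻¹)
    (constants at 35 °C)

Teal stands 0.49 points under the line and grey 0.20 points under it. At 1.5 h with the dawn charge of partner the flask holds 19.9%, against 22.6% in grey, so grey's nearness to the line is no proof of a rate free of partner. In grey at 0.600 h, catalyst intermediate C is made 0.989 times as fast as it is used up and catalyst intermediate B 0.983 times, each step taken net. Free catalyst in grey reads 40.5% of the catalyst charged at 0.750 h and 44.0% at 1.50 h, when 4.98% is spent. Read at 25 min, grey should hold 5.75% by the steady product rate; the flask holds 6.46%.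

Readings and results come from a simulation with constants of no real substance; the scatter is artificial.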